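**Plan**

- Ring C is cut at O1–C2 and C3–C4. It closes by 6-endo-dig oxa-Michael addition of the C8a phenol onto an aryloxy-ynone made from a lithium aryloxyacetylide and a C4 aldehyde, so the C2–OAr ether enters as an aryl ynol ether.
- Ring A is cut at C5–C6 and C4a–C8a into an acyclic 1,1,3-trioxygenated diene (C8a–C8–C7–C6, from methyl 2-prenylacetoacetate) and 3-methoxypropynal (C5–C4a–C4).
- Forward order: diene plus ynal gives ring A by Diels–Alder/aromatisation, then acetylide addition at C4, then oxidation and closure of ring C, then unmasking of the 5- and 4'-hydroxyls.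
- Enabling feature: ring A is a phloroglucinol ring. Its carbons C8a(O)–C8(prenyl)–C7(OMe)–C6(H) are a masked 2-prenylacetoacetate, and its C5(O)–C4a(–C4=O) edge is a push–pull alkoxy-ynal. The cycloaddition therefore fixes 5-O, 7-OMe and 8-prenyl and leaves the oxygen next to the prenyl group as the only free hydroxyl, the one that becomes O1.
- The target is achiral. The transient stereocentres (alpha-carbon of the keto ester, ketal carbon of the cycloadduct, carbinol before oxidation) are racemic and are destroyed.

Key step: step 5

Remark: the enol ether and the silyl ketene acetal are carried as mixtures of alkene isomers, which is without consequence because both alkene carbons end up in the aromatic ring.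

**Route**

Step 1
Reactants: 1 methyl acetoacetate; 2 prenyl bromide (1-bromo-3-methylbut-2-ene)
Product: 3 methyl 2-acetyl-5-methylhex-4-enoate (racemic)
Conditions: NaH (1.0 equiv), THF, 0 °C; then 2 (0.9 equiv), 0 °C to rt
Reagents that add atoms: none
Why: Acetoacetic ester alkylation (SN2) of the stabilised sodium enolate by a primary allylic bromide, the slight excess of 1 suppressing dialkylation.

Step 2
Reactants: 3 methyl 2-acetyl-5-methylhex-4-enoate
Product: 4 methyl 3-methoxy-2-(3-methylbut-2-enyl)but-2-enoate (E/Z mixture)
Conditions: Cs2CO3 (1.2 equiv), Me2SO4 (1.2 equiv), DMF, 0 °C to rt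
Reagents that add atoms: dimethyl sulfate COS(=O)(=O)OC
Why: O-alkylation of a dissociated beta-keto ester enolate by a hard methylating agent in a dipolar aprotic solvent, the already substituted alpha-carbon disfavouring C-methylation; either alkene isomer serves because the geometry is lost in step 3.

Step 3
Reactants: 4 methyl 3-methoxy-2-(3-methylbut-2-enyl)but-2-enoate
Product: 5 1,3-dimethoxy-2-(3-methylbut-2-enyl)-1-(trimethylsilyloxy)buta-1,3-diene
Conditions: LiN(iPr)2 (1.1 equiv), THF, −78 °C; Me3SiCl (1.3 equiv), −78 °C to rt; pentane, filtration, used crude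
Reagents that add atoms: chlorotrimethylsilane C[Si](C)(C)Cl
Why: Kinetic gamma-deprotonation of the 3-methoxy-enoate to the lithium dienolate and O-silylation (silyl ketene acetal formation, the standard access to 1-alkoxy-1-silyloxy-1,3-dienes).

Step 4
Reactants: 6 2-chloro-1,1-dimethoxyethane
Product: 8 3-methoxyprop-2-ynal, via lithium methoxyacetylide 7 (not isolated)
Conditions: LiNEt2 (3.1 equiv), THF, −10 to 0 °C; DMF (1.2 equiv), −78 to −20 °C; reverse quench into cold aqueous KH2PO4/Et2O; dried ethereal solution used directly
Reagents that add atoms: N,N-dimethylformamide CN(C)C=O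
Why: Twofold elimination (HCl and methanol) from the chloroacetal by lithium amide gives the alkoxyacetylide, which is formylated by DMF; the reverse quench into excess cold buffer collapses the hemiaminal and protonates the amines before they can add to the ynal.

Step 5
Reactants: 5 1,3-dimethoxy-2-(3-methylbut-2-enyl)-1-(trimethylsilyloxy)buta-1,3-diene; 8 3-methoxyprop-2-ynal
Product: 10 2-hydroxy-4,6-dimethoxy-3-(3-methylbut-2-enyl)benzaldehyde, via silyl ketal cycloadduct 9 (not isolated)
Conditions: 5 (1.3 equiv), toluene, 0 to 40 °C; then aqueous citric acid, THF, 0 °C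
Reagents that add atoms: none
Why: Normal-electron-demand [4+2] cycloaddition (in the limit a vinylogous Mukaiyama–Michael addition followed by ring closure) in which the unsubstituted CH2 terminus of 5, carrying the largest HOMO coefficient, bonds to the methoxy-bearing alkyne carbon beta to the formyl group and the ketene-acetal carbon bonds to the alpha-carbon, so that ring A is closed intermolecularly through the C5–C6 and C4a–C8a bonds (chromone numbering) as the cyclohexa-1,4-diene 9. Mild aqueous acid then cleaves the O–Si bond of the silyl ketal and methanol is lost, which aromatises the ring, driven by aromaticity and by the hydrogen bond from the new phenol to the formyl oxygen. The closest known reaction type is the Diels–Alder/aromatisation benzannulation of 1-alkoxy-1-silyloxy-1,3-dienes with alkynyl aldehydes, ketones and esters to give salicyl derivatives. The only stereocentre formed, the ketal carbon of 9, is racemic and becomes sp2 on aromatisation, so no stereocontrol is needed. The step needs regioselectivity, secured by the matched polarisation of the partners (donor oxygens at C1 and C3 of the diene, acceptor formyl and donor methoxy on the alkyne); chemoselectivity for the C≡C over the C=O bond, secured by running it thermally without Lewis acid; and retention of the ketene-acetal oxygen as the phenol, secured by hydrolysing the silyl ether before elimination. The product carries O5 as a methyl ether and the oxygen ortho to the prenyl group as the only free hydroxyl, which fixes which oxygen becomes O1 in step 8.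

Step 6
Reactants: 11 4-(methoxymethoxy)phenol; 12 trichloroethylene
Product: 13 1-[(E)-1,2-dichloroethenoxy]-4-(methoxymethoxy)benzene
Conditions: K2CO3 (1.5 equiv), DMF, 70 °C
Reagents that add atoms: none
Why: Base-mediated elimination of HCl from trichloroethylene and anti addition of the phenoxide to the dichloroacetylene so formed (known synthesis of aryl 1,2-dichlorovinyl ethers), giving the E isomer, the MOM acetal being inert to base.

Step 7
Reactants: 13 1-[(E)-1,2-dichloroethenoxy]-4-(methoxymethoxy)benzene; 10 2-hydroxy-4,6-dimethoxy-3-(3-methylbut-2-enyl)benzaldehyde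
Product: 15 2-{1-hydroxy-3-[4-(methoxymethoxy)phenoxy]prop-2-ynyl}-3,5-dimethoxy-6-(3-methylbut-2-enyl)phenol (racemic), via lithium aryloxyacetylide 14 (not isolated)
Conditions: 13 (1.5 equiv), n-BuLi (3.0 equiv), THF, −78 to −40 °C; then sodium phenoxide of 10 (NaH, THF, 0 °C), −78 to 0 °C; water at pH 7, no chromatography, crude taken on at once
Reagents that add atoms: none
Why: Dehydrochlorination followed by chlorine–lithium exchange turns the dichlorovinyl ether into the lithium ynol-ether acetylide (known ynol ether synthesis), which adds 1,2 to the aldehyde; the carbinol centre is racemic and is removed by oxidation in step 8.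

Step 8
Reactants: 15 2-{1-hydroxy-3-[4-(methoxymethoxy)phenoxy]prop-2-ynyl}-3,5-dimethoxy-6-(3-methylbut-2-enyl)phenol
Product: 17 5,7-dimethoxy-2-[4-(methoxymethoxy)phenoxy]-8-(3-methylbut-2-enyl)-4H-chromen-4-one, via aryloxy ynone 16 (not isolated)
Conditions: MnO2 (activated, 15 equiv), 4 Å molecular sieves, CH2Cl2, rt; filtration; K2CO3 (0.2 equiv), acetone, rt
Reagents that add atoms: none
Why: Neutral MnO2 oxidation of the benzylic propargylic alcohol gives the ynone, and the single free, chelated C8a hydroxyl then adds to the aryloxy-bearing alkyne carbon (base-catalysed 6-endo-dig oxa-Michael cyclisation, the ynone route to chromones), attack at the beta-carbon being favoured over 5-exo closure because only it gives a carbonyl-stabilised anion.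

Step 9
Reactants: 17 5,7-dimethoxy-2-[4-(methoxymethoxy)phenoxy]-8-(3-methylbut-2-enyl)-4H-chromen-4-one
Product: 18 5-hydroxy-7-methoxy-2-[4-(methoxymethoxy)phenoxy]-8-(3-methylbut-2-enyl)-4H-chromen-4-one
Conditions: MgI2·OEt2 (3 equiv), toluene–THF, 60 °C; aqueous Na2S2O3 work-up
Reagents that add atoms: none
Why: Chelation-controlled demethylation, in which magnesium held between the C4 carbonyl and the peri 5-methoxy oxygen activates only that methyl group for SN2 attack by iodide, so the 7-methoxy group, the prenyl alkene and the aryl ether should be spared; any loss of the MOM group here only anticipates step 10.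

Step 10
Reactants: 18 5-hydroxy-7-methoxy-2-[4-(methoxymethoxy)phenoxy]-8-(3-methylbut-2-enyl)-4H-chromen-4-one
Product: 19 7-O-methylepimedonin G, 5-hydroxy-2-(4-hydroxyphenoxy)-7-methoxy-8-(3-methylbut-2-enyl)-4H-chromen-4-one
Conditions: HCl (3 M aq)–MeOH, 40 °C
Reagents that add atoms: none
Why: Acid-catalysed acetal exchange (methanolysis of the MOM ether), the usual last step for prenylated phenols; no hydroxyl is ortho to the prenyl group, so chroman formation is not possible.

**Compound list**

1 | methyl acetoacetate | COC(=O)CC(C)=O | starting material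
2 | prenyl bromide (1-bromo-3-methylbut-2-ene) | CC(C)=CCBr | starting material
3 | methyl 2-acetyl-5-methylhex-4-enoate (racemic) | COC(=O)C(CC=C(C)C)C(C)=O | intermediate
4 | methyl 3-methoxy-2-(3-methylbut-2-enyl)but-2-enoate (E/Z mixture) | COC(=O)C(CC=C(C)C)=C(C)OC | intermediate
5 | 1,3-dimethoxy-2-(3-methylbut-2-enyl)-1-(trimethylsilyloxy)buta-1,3-diene (ketene-acetal isomer mixture) | COC(=C)C(CC=C(C)C)=C(OC)O[Si](C)(C)C | intermediate
6 | 2-chloro-1,1-dimethoxyethane | COC(CCl)OC | starting material
7 | lithium methoxyacetylide | [Li]C#COC | intermediate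
8 | 3-methoxyprop-2-ynal | COC#CC=O | intermediate
9 | 2,4,6-trimethoxy-5-(3-methylbut-2-enyl)-6-(trimethylsilyloxy)cyclohexa-1,4-diene-1-carbaldehyde (racemic) | COC1=C(C=O)C(OC)(O[Si](C)(C)C)C(CC=C(C)C)=C(OC)C1 | intermediate
10 | 2-hydroxy-4,6-dimethoxy-3-(3-methylbut-2-enyl)benzaldehyde | COc1cc(OC)c(CC=C(C)C)c(O)c1C=O | intermediate
11 | 4-(methoxymethoxy)phenol | COCOc1ccc(O)cc1 | starting material
12 | trichloroethylene | ClC=C(Cl)Cl | starting material
13 | 1-[(E)-1,2-dichloroethenoxy]-4-(methoxymethoxy)benzene | COCOc1ccc(O/C(Cl)=C\Cl)cc1 | intermediate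
14 | lithium [4-(methoxymethoxy)phenoxy]acetylide | [Li]C#COc1ccc(OCOC)cc1 | intermediate
15 | 2-{1-hydroxy-3-[4-(methoxymethoxy)phenoxy]prop-2-ynyl}-3,5-dimethoxy-6-(3-methylbut-2-enyl)phenol (racemic) | COCOc1ccc(OC#CC(O)c2c(O)c(CC=C(C)C)c(OC)cc2OC)cc1 | intermediate
16 | 1-[2-hydroxy-4,6-dimethoxy-3-(3-methylbut-2-enyl)phenyl]-3-[4-(methoxymethoxy)phenoxy]prop-2-yn-1-one | COCOc1ccc(OC#CC(=O)c2c(O)c(CC=C(C)C)c(OC)cc2OC)cc1 | intermediate
17 | 5,7-dimethoxy-2-[4-(methoxymethoxy)phenoxy]-8-(3-methylbut-2-enyl)-4H-chromen-4-one | COCOc1ccc(Oc2cc(=O)c3c(OC)cc(OC)c(CC=C(C)C)c3o2)cc1 | intermediate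
18 | 5-hydroxy-7-methoxy-2-[4-(methoxymethoxy)phenoxy]-8-(3-methylbut-2-enyl)-4H-chromen-4-one | COCOc1ccc(Oc2cc(=O)c3c(O)cc(OC)c(CC=C(C)C)c3o2)cc1 | intermediate
19 | 7-O-methylepimedonin G, 5-hydroxy-2-(4-hydroxyphenoxy)-7-methoxy-8-(3-methylbut-2-enyl)-4H-chromen-4-one | COc1cc(O)c2c(=O)cc(Oc3ccc(O)cc3)oc2c1CC=C(C)C | target

**Step count and risks**

Total steps: 10. Longest linear sequence: 8 (steps 1, 2, 3, 5, 7, 8, 9, 10).

Steps most likely to fail:

Step 5. The diene may react at the formyl group (hetero-Diels–Alder or vinylogous aldol) instead of at the alkyne, the push–pull ynal may polymerise, or the adduct may aromatise by loss of silanol instead of methanol. The fallback sets out from 7 and 5 and comes back at 10; it moves the dienophile to the ester oxidation level, where only the alkyne can react. Acetylide 7 is quenched with methyl chloroformate to give methyl 3-methoxyprop-2-ynoate F1. Thermal cycloaddition of F1 with 5 (toluene, 80 °C) should give the silyl ketal cycloadduct methyl 2,4,6-trimethoxy-5-(3-methylbut-2-enyl)-6-(trimethylsilyloxy)cyclohexa-1,4-diene-1-carboxylate F2, which the same acidic work-up should convert into methyl 2-hydroxy-4,6-dimethoxy-3-(3-methylbut-2-enyl)benzoate F3. LiAlH4 (THF, 0 °C) reduces the ester to 2-(hydroxymethyl)-3,5-dimethoxy-6-(3-methylbut-2-enyl)phenol F4, and MnO2 (CH2Cl2) re-oxidises the benzylic alcohol to aldehyde 10.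

Step 8. Oxidation and ring closure cannot be controlled separately in the free phenol: the ynone may be hydrated by the water formed on MnO2, may close in the 5-exo mode, or the electron-rich phenol may be oxidised. The fallback sets out from 10 and comes back at 17; it stages the sequence on a protected phenol. Silylation (t-BuMe2SiCl, imidazole, DMF) gives 2-[tert-butyl(dimethyl)silyl]oxy-4,6-dimethoxy-3-(3-methylbut-2-enyl)benzaldehyde F5. Addition of acetylide 14 gives 1-{2-[tert-butyl(dimethyl)silyl]oxy-4,6-dimethoxy-3-(3-methylbut-2-enyl)phenyl}-3-[4-(methoxymethoxy)phenoxy]prop-2-yn-1-ol F6. Anhydrous oxidation with the periodinane DMP (1,1,1-triacetoxy-1,2-benziodoxol-3-one) buffered by NaHCO3 gives 1-{2-[tert-butyl(dimethyl)silyl]oxy-4,6-dimethoxy-3-(3-methylbut-2-enyl)phenyl}-3-[4-(methoxymethoxy)phenoxy]prop-2-yn-1-one F7, which has no internal nucleophile and can be purified. Bu4NF (THF, 0 °C) then releases the phenoxide, which should close ring C to 17.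

Step 4. The liberated secondary amines may add to the ynal during the quench, or the volatile aldehyde may be lost on handling. The fallback sets out from 7 and comes back at 8; it replaces formylation by hydroxymethylation and oxidation. Acetylide 7 is treated with paraformaldehyde to give 3-methoxyprop-2-yn-1-ol F8, the amines are removed by aqueous extraction, and oxidation with MnO2 in CH2Cl2 should give an amine-free solution of 8 for direct use in step 5.

Further compounds
F1 | step 5 | methyl 3-methoxyprop-2-ynoate | COC#CC(=O)OC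
F2 | step 5 | methyl 2,4,6-trimethoxy-5-(3-methylbut-2-enyl)-6-(trimethylsilyloxy)cyclohexa-1,4-diene-1-carboxylate (racemic) | COC(=O)C1=C(OC)CC(OC)=C(CC=C(C)C)C1(OC)O[Si](C)(C)C
F3 | step 5 | methyl 2-hydroxy-4,6-dimethoxy-3-(3-methylbut-2-enyl)benzoate | COC(=O)c1c(O)c(CC=C(C)C)c(OC)cc1OC
F4 | step 5 | 2-(hydroxymethyl)-3,5-dimethoxy-6-(3-methylbut-2-enyl)phenol | OCc1c(O)c(CC=C(C)C)c(OC)cc1OC
F5 | step 8 | 2-[tert-butyl(dimethyl)silyl]oxy-4,6-dimethoxy-3-(3-methylbut-2-enyl)benzaldehyde | O=Cc1c(O[Si](C)(C)C(C)(C)C)c(CC=C(C)C)c(OC)cc1OC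
F6 | step 8 | 1-{2-[tert-butyl(dimethyl)silyl]oxy-4,6-dimethoxy-3-(3-methylbut-2-enyl)phenyl}-3-[4-(methoxymethoxy)phenoxy]prop-2-yn-1-ol (racemic) | COCOc1ccc(OC#CC(O)c2c(O[Si](C)(C)C(C)(C)C)c(CC=C(C)C)c(OC)cc2OC)cc1
F7 | step 8 | 1-{2-[tert-butyl(dimethyl)silyl]oxy-4,6-dimethoxy-3-(3-methylbut-2-enyl)phenyl}-3-[4-(methoxymethoxy)phenoxy]prop-2-yn-1-one | COCOc1ccc(OC#CC(=O)c2c(O[Si](C)(C)C(C)(C)C)c(CC=C(C)C)c(OC)cc2OC)cc1
F8 | step 4 | 3-methoxyprop-2-yn-1-ol | COC#CCO
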